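## Retrosynthetic overview

1. Ring labels: A is the 4-hydroxy-3-methoxyphenyl on C2 of the dihydrobenzofuran, B is its benzo ring, C is the 4-hydroxy-3-methoxyphenyl on the carbinol. The last skeletal bond is lactone C3–CH2(ring B), made by trans alkylation of the enolate of lactone 11 with benzylic bromide 26.
2. The strategy rests on one feature: the carbinol oxygen, the carbinol carbon, lactone C4 and lactone C5 (the OCH2 carbon) form a 1-aryl-1,3-diol on ring C, which is formaldehyde added across the C=C bond of the ring C styrene 6. It is made as the trans-4-aryl-1,3-dioxane 8 by an asymmetric Prins reaction, then unmasked and closed to the γ-lactone through the primary hydroxyl.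
3. Styrene 6 comes from vanillin by pivaloylation, E-selective Wittig olefination with the carboxyethyl ylide, and esterification.
4. Bromide 26: the dihydrofuran ring is closed by rhodium-carbenoid 1,5 C–H insertion of an aryl diazoacetate into the benzylic ether CH2 of ring A (C2–C3 bond), followed by epimerisation to trans and reduction; the ring B bromide is then turned into CH2Br.
5. Ring order: 1,3-dioxane (temporary), then γ-lactone; separately the dihydrofuran ring. Rings A, B and C are bought as vanillin (twice) and 4-bromo-2-methoxyphenol.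

Key step: step 4

Assumption: for each chiral catalyst (the confined acid of step 4, Rh2(PTTL)4 of step 12) the antipode that gives the drawn configuration is used; the sense of induction is fixed by a small trial with both antipodes.

Abbreviations: TBS = tert-butyldimethylsilyl; Piv = pivaloyl.

## Route

Step 1
Reactants: 1 vanillin
Product: 2 4-formyl-2-methoxyphenyl pivalate
Conditions: PivCl, Et3N, DMAP (cat.), CH2Cl2, 0 °C → rt
Reagents that add atoms: pivaloyl chloride, CC(C)(C)C(Cl)=O
Why: O-acylation of the phenol under nucleophilic catalysis; the pivalate lowers the donor power of ring C for step 4 and is hindered enough to pass the ylide and enolate steps.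

Step 2
Reactants: 2 vanillin pivalate; 3 (2-carboxyethyl)triphenylphosphonium bromide
Product: 5 (E)-4-(3-methoxy-4-pivaloyloxyphenyl)but-3-enoic acid, via ylide carboxylate 4 (not isolated)
Conditions: 3 (1.1 equiv), NaN(SiMe3)2 (2 equiv per 3), THF, 0 °C; then 2, −78 °C → rt; 1 M HCl work-up
Reagents that add atoms: none
Why: Wittig olefination; ylides that carry a carboxylate give the E alkene with aromatic aldehydes, and the hindered pivalate should not be attacked by the ylide or the silazide at low temperature.

Step 3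
Reactants: 5 butenoic acid
Product: 6 methyl (E)-4-(3-methoxy-4-pivaloyloxyphenyl)but-3-enoate
Conditions: MeI, KHCO3, DMF, rt
Reagents that add atoms: iodomethane, CI
Why: SN2 O-alkylation of the carboxylate under weakly basic conditions, which should leave the styrene double bond in place and the aryl ester intact.

Step 4
Reactants: 6 styrene ester; 7 formaldehyde (two units, from paraformaldehyde)
Product: 8 methyl 2-[(4R,5R)-4-(3-methoxy-4-pivaloyloxyphenyl)-1,3-dioxan-5-yl]acetate
Conditions: paraformaldehyde (4 equiv), confined chiral imino-imidodiphosphate Brønsted acid [(ArO)2P(=O)–NH–P(=N–SO2RF)(OAr)2 from 3,3′-diaryl-BINOL, 5 mol%], cyclohexane–CHCl3, 0 °C → rt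
Reagents that add atoms: none
Why: The chiral acid protonates a formaldehyde dimer held in its pocket, whose cationic carbon bonds to the alkene carbon remote from ring C (future lactone C4–C5 bond) while positive charge builds at the benzylic carbon, and the terminal oxygen of the same O–CH2–O unit then closes the C–O bond on the same alkene face in a concerted but asynchronous addition. The closest known reaction is the acid-catalysed Prins reaction of aryl alkenes with formaldehyde to 4-aryl-1,3-dioxanes, in its catalytic asymmetric form with confined imidodiphosphate-type acids, applied here to an E-1,2-disubstituted styrene. The 1,3-dioxane ring closes by C–O bond formation at the benzylic carbon, a formal [4+2] union of the C–O–C–O unit with the C=C bond. C5 (R, future lactone C4) and C4 (R, future carbinol) are created together: the chiral counter-anion chooses the alkene face and thereby both absolute configurations, and their trans, diequatorial relation follows from suprafacial addition to the E alkene. The step needs one alkene face and strict syn delivery; these are secured by the E geometry fixed in step 2, the non-polar medium, and the pivalate, which keeps ring C from supporting a free benzylic cation that could rotate, oligomerise or be captured by the ester carbonyl.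

Step 5
Reactants: 8 dioxane ester
Product: 10 (4R)-4-[(R)-hydroxy(3-methoxy-4-pivaloyloxyphenyl)methyl]dihydrofuran-2(3H)-one, via diol ester 9 (not isolated)
Conditions: HCl (1.25 M in MeOH), 45 °C, dimethoxymethane distilled off; NaHCO3, concentrate; PPTS (cat.), toluene, 45 °C
Reagents that add atoms: none
Why: Acid-catalysed transacetalisation with methanol removes the acetal carbon as dimethoxymethane, and the γ-hydroxy ester then lactonises through the primary hydroxyl, which acylates faster and is expected to give the more stable primary-alkyl lactone; neither stereocentre is touched because the pivalate disfavours ionisation of the benzylic C–O bond.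

Step 6
Reactants: 10 hydroxy lactone
Product: 11 (4R)-4-[(R)-(tert-butyldimethylsilyloxy)(3-methoxy-4-pivaloyloxyphenyl)methyl]dihydrofuran-2(3H)-one
Conditions: TBSOTf, 2,6-lutidine, CH2Cl2, −40 → 0 °C
Reagents that add atoms: tert-butyldimethylsilyl trifluoromethanesulfonate, CC(C)(C)[Si](C)(C)OS(=O)(=O)C(F)(F)F
Why: Silyl ether formation at the hindered secondary benzylic alcohol with the silyl triflate; it blocks translactonisation and proton transfer to the enolate in step 17.

Step 7
Reactants: 1 vanillin
Product: 12 4-(tert-butyldimethylsilyloxy)-3-methoxybenzaldehyde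
Conditions: TBSCl, imidazole, DMF, rt
Reagents that add atoms: tert-butyldimethylsilyl chloride, CC(C)(C)[Si](C)(C)Cl
Why: Imidazole-promoted silylation of the phenol, which masks ring A until the end and is removable under the conditions of step 18.

Step 8
Reactants: 12 silylated vanillin
Product: 13 [4-(tert-butyldimethylsilyloxy)-3-methoxyphenyl]methanol
Conditions: NaBH4, MeOH–THF, 0 °C
Reagents that add atoms: none
Why: Borohydride reduction of the aldehyde to the benzylic alcohol; the aryl silyl ether is stable to borohydride at 0 °C.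

Step 9
Reactants: 14 4-bromo-2-methoxyphenol
Product: 15 4-bromo-2-iodo-6-methoxyphenol
Conditions: NIS, p-TsOH (cat.), MeCN, 0 °C → rt
Reagents that add atoms: N-iodosuccinimide, O=C1CCC(=O)N1I
Why: Electrophilic aromatic iodination directed by the hydroxyl group to its only free ortho position, the para position being blocked by bromine.

Step 10
Reactants: 15 iodophenol; 13 benzylic alcohol
Product: 16 tert-butyl{4-[(4-bromo-2-iodo-6-methoxyphenoxy)methyl]-2-methoxyphenoxy}dimethylsilane
Conditions: PPh3, DIAD, THF, 0 °C → rt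
Reagents that add atoms: none
Why: Mitsunobu etherification of the acidic phenol with the activated primary benzylic alcohol under neutral conditions that spare the aryl silyl ether.

Step 11
Reactants: 16 aryl iodide; 17 ethyl diazoacetate
Product: 18 ethyl 2-[5-bromo-2-{[4-(tert-butyldimethylsilyloxy)-3-methoxybenzyl]oxy}-3-methoxyphenyl]-2-diazoacetate
Conditions: Pd(PPh3)4 (5 mol%), Ag2CO3 (0.5 equiv), Et3N, toluene, rt
Reagents that add atoms: none
Why: Palladium-catalysed cross-coupling of the diazoacetate C–H bond with an aryl iodide with retention of the diazo group; zerovalent palladium inserts into C–I much faster than into C–Br at room temperature, so the bromide is kept.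

Step 12
Reactants: 18 aryl diazoacetate
Product: 20 ethyl (2S,3S)-5-bromo-2-[4-(tert-butyldimethylsilyloxy)-3-methoxyphenyl]-7-methoxy-2,3-dihydrobenzofuran-3-carboxylate, via cis ester 19 (not isolated)
Conditions: Rh2(R-PTTL)4 (1 mol%; dirhodium tetrakis[N-phthaloyl-(R)-tert-leucinate]), toluene, −60 °C; then DBU, 40 °C
Reagents that add atoms: none
Why: Intramolecular 1,5 C–H insertion of the donor/acceptor rhodium carbenoid into the ether-activated benzylic CH2 of ring A closes the dihydrofuran ring, the chiral divalent rhodium carboxylate selecting the enantiotopic hydrogen and so setting C2 (S) in the cis ester, after which DBU equilibrates C3 through the ester enolate to the more stable trans (2S,3S) isomer.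

Step 13
Reactants: 20 trans ester
Product: 21 [(2S,3R)-5-bromo-2-[4-(tert-butyldimethylsilyloxy)-3-methoxyphenyl]-7-methoxy-2,3-dihydrobenzofuran-3-yl]methanol
Conditions: LiBH4, THF, 0 °C → rt
Reagents that add atoms: none
Why: Hydride reduction of the ester to the primary alcohol with LiBH4, which leaves aryl bromide and silyl ether alone; the C3 descriptor changes only through the priority rules.

Step 14
Reactants: 21 primary alcohol
Product: 22 tert-butyl{[(2S,3R)-5-bromo-2-[4-(tert-butyldimethylsilyloxy)-3-methoxyphenyl]-7-methoxy-2,3-dihydrobenzofuran-3-yl]methoxy}dimethylsilane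
Conditions: TBSCl, imidazole, DMF, rt
Reagents that add atoms: tert-butyldimethylsilyl chloride, CC(C)(C)[Si](C)(C)Cl
Why: Silylation of the primary alcohol so that it survives the organolithium and enolate steps.

Step 15
Reactants: 22 aryl bromide
Product: 25 [(2S,3R)-3-[(tert-butyldimethylsilyloxy)methyl]-2-[4-(tert-butyldimethylsilyloxy)-3-methoxyphenyl]-7-methoxy-2,3-dihydrobenzofuran-5-yl]methanol, via aryllithium 23 (not isolated), via aldehyde 24 (not isolated)
Conditions: n-BuLi, THF, −78 °C; DMF, −78 → −40 °C; AcOH (1 equiv) in MeOH, then NaBH4, −40 → 0 °C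
Reagents that add atoms: N,N-dimethylformamide, CN(C)C=O
Why: Bromine–lithium exchange, Bouveault formylation of the aryllithium and borohydride reduction in one flask turn the ring B bromide into the benzylic alcohol, the exchange at −78 °C being faster than any deprotonation next to the ring oxygen.

Step 16
Reactants: 25 benzylic alcohol
Product: 26 {[(2S,3R)-5-(bromomethyl)-2-[4-(tert-butyldimethylsilyloxy)-3-methoxyphenyl]-7-methoxy-2,3-dihydrobenzofuran-3-yl]methoxy}(tert-butyl)dimethylsilane
Conditions: CBr4, PPh3, CH2Cl2, 0 °C; filtered through a short pad and used at once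
Reagents that add atoms: carbon tetrabromide, BrC(Br)(Br)Br
Why: Appel bromination of the benzylic alcohol under neutral conditions that the silyl ethers and the cyclic benzylic ether tolerate.

Step 17
Reactants: 11 silylated lactone; 26 benzylic bromide
Product: 28 (3R,4R)-4-[(R)-(tert-butyldimethylsilyloxy)(3-methoxy-4-pivaloyloxyphenyl)methyl]-3-{[(2S,3R)-3-[(tert-butyldimethylsilyloxy)methyl]-2-[4-(tert-butyldimethylsilyloxy)-3-methoxyphenyl]-7-methoxy-2,3-dihydrobenzofuran-5-yl]methyl}dihydrofuran-2(3H)-one, via lithium enolate 27 (not isolated)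
Conditions: LiN(SiMe3)2 (1.05 equiv), THF, −78 °C; then 26, DMPU, −78 → −40 °C
Reagents that add atoms: none
Why: Alkylation of the lactone lithium enolate with the benzylic bromide, in which the electrophile enters anti to the large C4 substituent and so sets C3 (R, trans), the usual outcome for β-substituted γ-butyrolactones.

Step 18
Reactants: 28 coupled lactone
Product: 29 (3R,4R)-4-[(R)-(tert-butyldimethylsilyloxy)(4-hydroxy-3-methoxyphenyl)methyl]-3-{[(2S,3R)-3-[(tert-butyldimethylsilyloxy)methyl]-2-(4-hydroxy-3-methoxyphenyl)-7-methoxy-2,3-dihydrobenzofuran-5-yl]methyl}dihydrofuran-2(3H)-one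
Conditions: K2CO3, MeOH–THF, 0 °C → rt; AcOH quench
Reagents that add atoms: none
Why: Base-catalysed methanolysis removes the aryl pivalate and the aryl silyl ether (phenoxide leaving groups) while the two alkyl silyl ethers stay, and a lactone opened by methoxide can reclose only through the primary oxygen because the carbinol is still silylated.

Step 19
Reactants: 29 bis-silyl diphenol
Product: 30 (3R,4R)-4-[(R)-hydroxy(4-hydroxy-3-methoxyphenyl)methyl]-3-{[(2S,3R)-2-(4-hydroxy-3-methoxyphenyl)-3-(hydroxymethyl)-7-methoxy-2,3-dihydrobenzofuran-5-yl]methyl}dihydrofuran-2(3H)-one (CNP0233460.1)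
Conditions: HF·pyridine, pyridine, THF, 0 °C → rt
Reagents that add atoms: none
Why: Fluoride cleavage of the two alkyl silyl ethers in a buffered, weakly acidic medium, which avoids base-induced quinone methide epimerisation or translactonisation and acid-induced cyclisation of the free 4-hydroxybenzylic alcohol.

## Compound list

1 | vanillin | COc1cc(C=O)ccc1O | starting material
2 | 4-formyl-2-methoxyphenyl pivalate | COc1cc(C=O)ccc1OC(=O)C(C)(C)C | intermediate
3 | (2-carboxyethyl)triphenylphosphonium bromide | OC(=O)CC[P+](c1ccccc1)(c1ccccc1)c1ccccc1.[Br-] | starting material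
4 | sodium 3-(triphenyl-λ5-phosphanylidene)propanoate (ylide carboxylate) | [Na+].[O-]C(=O)CC=P(c1ccccc1)(c1ccccc1)c1ccccc1 | intermediate
5 | (E)-4-(3-methoxy-4-pivaloyloxyphenyl)but-3-enoic acid | OC(=O)C/C=C/c1ccc(OC(=O)C(C)(C)C)c(OC)c1 | intermediate
6 | methyl (E)-4-(3-methoxy-4-pivaloyloxyphenyl)but-3-enoate | COC(=O)C/C=C/c1ccc(OC(=O)C(C)(C)C)c(OC)c1 | intermediate
7 | formaldehyde (as paraformaldehyde) | C=O | starting material
8 | methyl 2-[(4R,5R)-4-(3-methoxy-4-pivaloyloxyphenyl)-1,3-dioxan-5-yl]acetate | COC(=O)C[C@@H]1COCO[C@H]1c1ccc(OC(=O)C(C)(C)C)c(OC)c1 | intermediate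
9 | methyl (3R,4R)-4-hydroxy-3-(hydroxymethyl)-4-(3-methoxy-4-pivaloyloxyphenyl)butanoate | COC(=O)C[C@H](CO)[C@@H](O)c1ccc(OC(=O)C(C)(C)C)c(OC)c1 | intermediate
10 | (4R)-4-[(R)-hydroxy(3-methoxy-4-pivaloyloxyphenyl)methyl]dihydrofuran-2(3H)-one | O=C1C[C@H](CO1)[C@@H](O)c1ccc(OC(=O)C(C)(C)C)c(OC)c1 | intermediate
11 | (4R)-4-[(R)-(tert-butyldimethylsilyloxy)(3-methoxy-4-pivaloyloxyphenyl)methyl]dihydrofuran-2(3H)-one | O=C1C[C@H](CO1)[C@@H](O[Si](C)(C)C(C)(C)C)c1ccc(OC(=O)C(C)(C)C)c(OC)c1 | intermediate
12 | 4-(tert-butyldimethylsilyloxy)-3-methoxybenzaldehyde | COc1cc(C=O)ccc1O[Si](C)(C)C(C)(C)C | intermediate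
13 | [4-(tert-butyldimethylsilyloxy)-3-methoxyphenyl]methanol | COc1cc(CO)ccc1O[Si](C)(C)C(C)(C)C | intermediate
14 | 4-bromo-2-methoxyphenol | COc1cc(Br)ccc1O | starting material
15 | 4-bromo-2-iodo-6-methoxyphenol | COc1cc(Br)cc(I)c1O | intermediate
16 | tert-butyl{4-[(4-bromo-2-iodo-6-methoxyphenoxy)methyl]-2-methoxyphenoxy}dimethylsilane | COc1cc(Br)cc(I)c1OCc1ccc(O[Si](C)(C)C(C)(C)C)c(OC)c1 | intermediate
17 | ethyl diazoacetate | CCOC(=O)C=[N+]=[N-] | starting material
18 | ethyl 2-[5-bromo-2-{[4-(tert-butyldimethylsilyloxy)-3-methoxybenzyl]oxy}-3-methoxyphenyl]-2-diazoacetate | CCOC(=O)C(=[N+]=[N-])c1cc(Br)cc(OC)c1OCc1ccc(O[Si](C)(C)C(C)(C)C)c(OC)c1 | intermediate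
19 | ethyl (2S,3R)-5-bromo-2-[4-(tert-butyldimethylsilyloxy)-3-methoxyphenyl]-7-methoxy-2,3-dihydrobenzofuran-3-carboxylate (cis) | COc1cc([C@H]2Oc3c(OC)cc(Br)cc3[C@H]2C(=O)OCC)ccc1O[Si](C)(C)C(C)(C)C | intermediate
20 | ethyl (2S,3S)-5-bromo-2-[4-(tert-butyldimethylsilyloxy)-3-methoxyphenyl]-7-methoxy-2,3-dihydrobenzofuran-3-carboxylate (trans) | COc1cc([C@H]2Oc3c(OC)cc(Br)cc3[C@@H]2C(=O)OCC)ccc1O[Si](C)(C)C(C)(C)C | intermediate
21 | [(2S,3R)-5-bromo-2-[4-(tert-butyldimethylsilyloxy)-3-methoxyphenyl]-7-methoxy-2,3-dihydrobenzofuran-3-yl]methanol | COc1cc([C@H]2Oc3c(OC)cc(Br)cc3[C@@H]2CO)ccc1O[Si](C)(C)C(C)(C)C | intermediate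
22 | tert-butyl{[(2S,3R)-5-bromo-2-[4-(tert-butyldimethylsilyloxy)-3-methoxyphenyl]-7-methoxy-2,3-dihydrobenzofuran-3-yl]methoxy}dimethylsilane | COc1cc([C@H]2Oc3c(OC)cc(Br)cc3[C@@H]2CO[Si](C)(C)C(C)(C)C)ccc1O[Si](C)(C)C(C)(C)C | intermediate
23 | [(2S,3R)-3-[(tert-butyldimethylsilyloxy)methyl]-2-[4-(tert-butyldimethylsilyloxy)-3-methoxyphenyl]-7-methoxy-2,3-dihydrobenzofuran-5-yl]lithium | COc1cc([C@H]2Oc3c(OC)cc([Li])cc3[C@@H]2CO[Si](C)(C)C(C)(C)C)ccc1O[Si](C)(C)C(C)(C)C | intermediate
24 | (2S,3R)-3-[(tert-butyldimethylsilyloxy)methyl]-2-[4-(tert-butyldimethylsilyloxy)-3-methoxyphenyl]-7-methoxy-2,3-dihydrobenzofuran-5-carbaldehyde | COc1cc([C@H]2Oc3c(OC)cc(C=O)cc3[C@@H]2CO[Si](C)(C)C(C)(C)C)ccc1O[Si](C)(C)C(C)(C)C | intermediate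
25 | [(2S,3R)-3-[(tert-butyldimethylsilyloxy)methyl]-2-[4-(tert-butyldimethylsilyloxy)-3-methoxyphenyl]-7-methoxy-2,3-dihydrobenzofuran-5-yl]methanol | COc1cc([C@H]2Oc3c(OC)cc(CO)cc3[C@@H]2CO[Si](C)(C)C(C)(C)C)ccc1O[Si](C)(C)C(C)(C)C | intermediate
26 | {[(2S,3R)-5-(bromomethyl)-2-[4-(tert-butyldimethylsilyloxy)-3-methoxyphenyl]-7-methoxy-2,3-dihydrobenzofuran-3-yl]methoxy}(tert-butyl)dimethylsilane | COc1cc([C@H]2Oc3c(OC)cc(CBr)cc3[C@@H]2CO[Si](C)(C)C(C)(C)C)ccc1O[Si](C)(C)C(C)(C)C | intermediate
27 | lithium (4R)-4-[(R)-(tert-butyldimethylsilyloxy)(3-methoxy-4-pivaloyloxyphenyl)methyl]-4,5-dihydrofuran-2-olate (enolate of 11) | [Li+].[O-]C1=C[C@H](CO1)[C@@H](O[Si](C)(C)C(C)(C)C)c1ccc(OC(=O)C(C)(C)C)c(OC)c1 | intermediate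
28 | (3R,4R)-4-[(R)-(tert-butyldimethylsilyloxy)(3-methoxy-4-pivaloyloxyphenyl)methyl]-3-{[(2S,3R)-3-[(tert-butyldimethylsilyloxy)methyl]-2-[4-(tert-butyldimethylsilyloxy)-3-methoxyphenyl]-7-methoxy-2,3-dihydrobenzofuran-5-yl]methyl}dihydrofuran-2(3H)-one | COc1cc([C@H]2Oc3c(OC)cc(C[C@H]4C(=O)OC[C@@H]4[C@@H](O[Si](C)(C)C(C)(C)C)c4ccc(OC(=O)C(C)(C)C)c(OC)c4)cc3[C@@H]2CO[Si](C)(C)C(C)(C)C)ccc1O[Si](C)(C)C(C)(C)C | intermediate
29 | (3R,4R)-4-[(R)-(tert-butyldimethylsilyloxy)(4-hydroxy-3-methoxyphenyl)methyl]-3-{[(2S,3R)-3-[(tert-butyldimethylsilyloxy)methyl]-2-(4-hydroxy-3-methoxyphenyl)-7-methoxy-2,3-dihydrobenzofuran-5-yl]methyl}dihydrofuran-2(3H)-one | COc1cc([C@H]2Oc3c(OC)cc(C[C@H]4C(=O)OC[C@@H]4[C@@H](O[Si](C)(C)C(C)(C)C)c4ccc(O)c(OC)c4)cc3[C@@H]2CO[Si](C)(C)C(C)(C)C)ccc1O | intermediate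
30 | (3R,4R)-4-[(R)-hydroxy(4-hydroxy-3-methoxyphenyl)methyl]-3-{[(2S,3R)-2-(4-hydroxy-3-methoxyphenyl)-3-(hydroxymethyl)-7-methoxy-2,3-dihydrobenzofuran-5-yl]methyl}dihydrofuran-2(3H)-one | COc1cc([C@H]2Oc3c(OC)cc(C[C@H]4C(=O)OC[C@@H]4[C@@H](O)c4ccc(O)c(OC)c4)cc3[C@@H]2CO)ccc1O | target

## Step count

Total: 19 steps. Longest linear sequence: 12 steps (7, 8, 10, 11, 12, 13, 14, 15, 16, 17, 18, 19).

## Steps most likely to fail

Step 4 (Prins reaction). The internal alkene with its CH2CO2Me arm may react too slowly in the confined pocket or with poor facial selectivity. A stepwise path through a free benzylic cation would erode the trans relation, start oligomerisation with formaldehyde, or let the ester carbonyl capture the benzylic carbon. The fallback builds the 1,3-diol by an aldol C–C bond instead. It sets out from aldehyde 2: methyl 4-oxobutanoate is added slowly to 2 and L-proline (20 mol%) in DMF at 4 °C. This enamine cross-aldol of an aldehyde donor with an aromatic aldehyde acceptor is anti-selective and should give methyl (3S,4R)-3-formyl-4-hydroxy-4-(3-methoxy-4-pivaloyloxyphenyl)butanoate F1. NaBH4 added to the same flask at −20 °C reduces the formyl group and gives diol ester 9, where the route is rejoined for the lactonisation of step 5; the syn isomer would be removed at lactone 10.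

Step 5 (acetal cleavage and lactonisation). Acid strong enough to open the formaldehyde acetal may ionise the benzylic C–O bond (epimerisation or methyl ether formation) or methanolyse the pivalate, and the lactone may close in part through the benzylic hydroxyl. The fallback sets out from dioxane 8 and fixes the regiochemistry by protecting groups. The acetal is cleaved without protic acid by TMSOTf and 2,2′-bipyridyl in CH2Cl2 at 0 °C followed by water, giving diol ester 9. Both hydroxyls are silylated at once (TBSOTf, 2,6-lutidine, −78 °C) to methyl (3R,4R)-4-(tert-butyldimethylsilyloxy)-3-[(tert-butyldimethylsilyloxy)methyl]-4-(3-methoxy-4-pivaloyloxyphenyl)butanoate F2. The primary silyl ether alone is removed (HF·pyridine, pyridine, THF, 0 °C) to methyl (3R,4R)-4-(tert-butyldimethylsilyloxy)-3-(hydroxymethyl)-4-(3-methoxy-4-pivaloyloxyphenyl)butanoate F3. This lactonises (PPTS, toluene, 45 °C) through the only free hydroxyl and comes back to the route at 11.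

Step 11 (coupling of the diazoacetate). The diazo partner may decompose at palladium or silver faster than it couples with the hindered, electron-rich ortho-alkoxy aryl iodide, and some insertion into the C–Br bond may occur. The fallback sets out from iodide 16 and separates C–C bond formation from diazo installation. Negishi coupling with the Reformatsky reagent BrZnCH2CO2Et (Pd(PPh3)4, THF, 50 °C, iodide-selective) gives ethyl 2-[5-bromo-2-{[4-(tert-butyldimethylsilyloxy)-3-methoxybenzyl]oxy}-3-methoxyphenyl]acetate F4. Regitz diazo transfer (4-acetamidobenzenesulfonyl azide, DBU, MeCN, 0 °C → rt) then returns to the route at 18.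

## Further compounds

F1 | step 4 | methyl (3S,4R)-3-formyl-4-hydroxy-4-(3-methoxy-4-pivaloyloxyphenyl)butanoate | COC(=O)C[C@H](C=O)[C@@H](O)c1ccc(OC(=O)C(C)(C)C)c(OC)c1
F2 | step 5 | methyl (3R,4R)-4-(tert-butyldimethylsilyloxy)-3-[(tert-butyldimethylsilyloxy)methyl]-4-(3-methoxy-4-pivaloyloxyphenyl)butanoate | COC(=O)C[C@H](CO[Si](C)(C)C(C)(C)C)[C@@H](O[Si](C)(C)C(C)(C)C)c1ccc(OC(=O)C(C)(C)C)c(OC)c1
F3 | step 5 | methyl (3R,4R)-4-(tert-butyldimethylsilyloxy)-3-(hydroxymethyl)-4-(3-methoxy-4-pivaloyloxyphenyl)butanoate | COC(=O)C[C@H](CO)[C@@H](O[Si](C)(C)C(C)(C)C)c1ccc(OC(=O)C(C)(C)C)c(OC)c1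
F4 | step 11 | ethyl 2-[5-bromo-2-{[4-(tert-butyldimethylsilyloxy)-3-methoxybenzyl]oxy}-3-methoxyphenyl]acetate | CCOC(=O)Cc1cc(Br)cc(OC)c1OCc1ccc(O[Si](C)(C)C(C)(C)C)c(OC)c1
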